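Amounts first: I counted substrate and target as fractions of the substrate charged.

| setting | birch | larch | noon | summer | autumn |
|---|---|---|---|---|---|
| substrate | 0.30 M | 0.30 M | 0.30 M | 0.30 M | 0.30 M |
| reagent | 0.45 M | 0.45 M | 0.450 M | 0.450 M | 0.450 M |
| catalyst | 6.3 mM | 9.9 mM | 4.5 mM | 4.5 mM | 4.5 mM |
| added ligand | 5 mM | 5 mM | 5.0 mM | 5.0 mM | 5.0 mM |
| temperature | 78 °C | 94 °C | 100 °C | 70 °C | 85 °C |
| remark | run made earlier | run made earlier |  |  |  |
| time |  |  | 8.0 h | 8.0 h | 8.0 h |

- birch (time / h: target / %, substrate / %): 1.33: 59, 36; 2.50: 58, 35; 6.00: 53, 35; 15.0: 48, 27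
- larch (time / h: target / %, substrate / %): 0.417: 48, 50; 0.833: 43, 44; 2.00: 44, 40; 5.00: 38, 38

(scatter of a reading: 1.5 percentage points)



- the flask that comes out highest in amount of target, in percent of the substrate charged, or "all alike" when all lie within 1.5 percentage points (noon / summer / autumn / all alike)
- target at the end, in percent of the substrate charged, noon
- target at the end, in percent of the substrate charged, summer
- target at the end, in percent of the substrate charged, autumn

1. Start. Birch's target climbed at an average 0.444 h⁻¹ up to its first reading. Scaled to the catalyst charge, I took 0.317 h⁻¹ for summer.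

2. Fade. Past the knee, birch's target sank from 59% to 48%. I treated this as a pseudo-first-order loss and named its fade rate, the fraction of target lost per hour past the knee: 0.0151 h⁻¹ in birch, and 0.0510 h⁻¹ in larch.

3. Level. Run back along the fade, the readings gave a level of 60.2% in birch and 49.0% in larch. The two runs also differ in catalyst, but I assumed that level and fade follow temperature, and I carried both geometrically along it: interpolating for autumn, extrapolating for summer and noon.

4. Knee. Summer's level came to 66.7%. At the scaled slope that is reached near 2.10 h, earlier than the end at 8.0 h, so the curve should bend well inside the run.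

5. End. Summer fades at 0.00821 h⁻¹, which leaves 62.5%. Autumn has level 55.0% and fade 0.0257 h⁻¹, leaving 44.8%. Noon has level 45.4% and fade 0.0805 h⁻¹, leaving 23.9%. I chose summer.

6. Forecast. It also named summer, but with lower ends than mine: noon 12%, summer 54%, autumn 29%. Its ground was “So the catalyst dies quickly, and it dies relatively faster when hot.”

7. Result. Summer gave 63.0%, autumn 42.3% and noon 20.7%.

    substrate + target → side product (k = 0.0770 L mol⁻¹ h⁻¹, Ea = 90.0 kJ mol⁻¹)
    substrate + reagent + catalyst ⇌ target + catalyst, rate k2*[substrate]*[reagent]*[catalyst] forward; the back reaction follows from the equilibrium constant (K = 8.50 L mol⁻¹, k = 3400 L² mol⁻² h⁻¹, Ea = 41.0 kJ mol⁻¹, ΔH = −42.0 kJ mol⁻¹)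
    catalyst + added ligand ⇌ idle complex (K = 580 L mol⁻¹, k = 160 L mol⁻¹ h⁻¹, Ea = 77.0 kJ mol⁻¹, ΔH = 5.00 kJ mol⁻¹)
    (constants at 70 °C)

Changing only the catalyst amount from birch's to noon's left birch's last-reading figure at 46.7%, from 46.7%. Autumn's fade of 0.0257 h⁻¹ then carried its 42.3% from 8.0 h to 15 h, giving 35.4%. The simulated autumn reading at that time stood at 34.8%.

All runs were computed for substances that don't exist; scatter was added.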